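**Assumption:** the target SMILES contains no stereocentre and no stereogenic double bond. Bleochrin A is therefore achiral and no enantiocontrol is needed. Transient stereocentres are carried as racemates or mixtures and are erased later.

## Retrosynthetic overview
1. Target ⇒ penta-O-benzyl stilbene. One final hydrogenation saturates the C=C bond and removes all five benzyl ethers.
2. Stilbene ⇒ 2,3-diaryl-3-hydroxypropanoic acid by decarboxylative dehydration ⇒ ring A benzaldehyde + dianion of the ring B arylacetic acid. This intermolecular aldol addition forms the key C–C bond of the ethano bridge.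
3. Ring A aldehyde ⇒ 4-bromo-3,5-dihydroxybenzoic acid. The C4 arm comes from Negishi benzylation. The C2 arm comes from formylation (C2 and C6 are symmetry-equivalent), chelation-controlled O3 debenzylation and methylation, aryl Grignard addition, and reductive lactone opening.
4. Ring B acid ⇒ (3-hydroxyphenyl)acetic acid, by para-bromination and Negishi coupling with the same benzylzinc reagent.
5. Ring order: all five benzene rings are bought and none is built. The only ring formed is a transient phthalide lactone on ring A (step 9), which is reopened in step 10.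

## Route

### Shared benzylzinc reagent

Step 1
Reactants: 1 4-(benzyloxy)benzyl chloride
Product: 2 [4-(benzyloxy)benzyl]zinc chloride (titrated THF solution, used in steps 4 and 15)
Conditions: Zn dust (activated), LiCl, THF, 25 °C
Reagents that add atoms: zinc, [Zn]
Why: LiCl-assisted direct insertion of zinc into the benzylic C–Cl bond gives an ester-tolerant benzylzinc chloride with little Wurtz dimer.

### Ring A aldehyde

Step 2
Reactants: 3 4-bromo-3,5-dihydroxybenzoic acid
Product: 4 methyl 4-bromo-3,5-dihydroxybenzoate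
Conditions: MeOH, cat. H2SO4, reflux
Reagents that add atoms: methanol, CO
Why: Fischer esterification in excess methanol goes to completion and leaves the phenols and the aryl bromide untouched.

Step 3
Reactants: 4 methyl 4-bromo-3,5-dihydroxybenzoate
Product: 5 methyl 3,5-bis(benzyloxy)-4-bromobenzoate
Conditions: BnBr (2.4 equiv), K2CO3, DMF, 60 °C
Reagents that add atoms: benzyl bromide, BrCc1ccccc1
Why: Williamson ether synthesis on two equivalent phenols needs no selectivity.

Step 4
Reactants: 5 methyl 3,5-bis(benzyloxy)-4-bromobenzoate; 2 [4-(benzyloxy)benzyl]zinc chloride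
Product: 6 methyl 3,5-bis(benzyloxy)-4-[4-(benzyloxy)benzyl]benzoate
Conditions: Pd(OAc)2 (2 mol %), SPhos (4 mol %), THF, 25→50 °C
Reagents that add atoms: none
Why: In this Negishi cross-coupling the para ester speeds oxidative addition of the flanked bromide to zerovalent palladium, the bulky biaryl phosphine copes with two ortho substituents, and the organozinc spares the ester.

Step 5
Reactants: 6 methyl 3,5-bis(benzyloxy)-4-[4-(benzyloxy)benzyl]benzoate
Product: 8 methyl 3,5-bis(benzyloxy)-4-[4-(benzyloxy)benzyl]-2-formylbenzoate, via aryl iminium chloride 7 (not isolated)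
Conditions: POCl3 (3 equiv), DMF, 0→80 °C; then ice–water, 25 °C
Reagents that add atoms: N,N-dimethylformamide, CN(C)C=O; water, O
Why: In this Vilsmeier–Haack formylation the weak electrophile attacks only ring A, whose two alkoxy donors reinforce each other ortho and para, and C2 and C6 are equivalent by symmetry, so one regioisomer results.

Step 6
Reactants: 8 methyl 3,5-bis(benzyloxy)-4-[4-(benzyloxy)benzyl]-2-formylbenzoate
Product: 9 methyl 5-(benzyloxy)-4-[4-(benzyloxy)benzyl]-2-formyl-3-hydroxybenzoate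
Conditions: MgBr2·OEt2 (3 equiv), toluene/Et2O, 80 °C; then dilute aq HCl
Reagents that add atoms: none
Why: In this chelation-controlled Lewis-acid debenzylation magnesium binds between the formyl oxygen and O3, so bromide removes only the benzyl group ortho to the aldehyde, which differentiates O3 from O5.

Step 7
Reactants: 9 methyl 5-(benzyloxy)-4-[4-(benzyloxy)benzyl]-2-formyl-3-hydroxybenzoate
Product: 10 methyl 5-(benzyloxy)-4-[4-(benzyloxy)benzyl]-2-formyl-3-methoxybenzoate
Conditions: MeI (3 equiv), K2CO3, DMF, 40 °C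
Reagents that add atoms: iodomethane, CI
Why: Williamson O-methylation of the only free phenol with the smallest alkylating agent overcomes both the hydrogen bond and the flanking groups.

Step 8
Reactants: 11 1-(benzyloxy)-4-bromobenzene
Product: 12 [4-(benzyloxy)phenyl]magnesium bromide (THF solution)
Conditions: Mg turnings, THF, 25→50 °C
Reagents that add atoms: magnesium, [Mg]
Why: This is a standard Grignard formation from an aryl bromide, and the benzyl ether is inert to it.

Step 9
Reactants: 10 methyl 5-(benzyloxy)-4-[4-(benzyloxy)benzyl]-2-formyl-3-methoxybenzoate; 12 [4-(benzyloxy)phenyl]magnesium bromide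
Product: 14 racemic 6-(benzyloxy)-5-[4-(benzyloxy)benzyl]-3-[4-(benzyloxy)phenyl]-4-methoxy-2-benzofuran-1(3H)-one, via bromomagnesium alkoxide 13 (not isolated)
Conditions: 12 (1.15 equiv), THF, −78→25 °C; then dilute aq HCl
Reagents that add atoms: none
Why: Grignard 1,2-addition to the aldehyde outruns attack on the ester, the alkoxide then lactonises onto the neighbouring ester, and the new stereocentre forms as a racemate that step 10 removes.

Step 10
Reactants: 14 racemic 3-arylphthalide
Product: 15 5-(benzyloxy)-2,4-bis[4-(benzyloxy)benzyl]-3-methoxybenzoic acid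
Conditions: Zn dust (excess, activated with cat. CuSO4), 10% aq KOH, pyridine, reflux; filter; aq HCl to pH 1
Reagents that add atoms: none
Why: This classical zinc–alkali reductive cleavage breaks the doubly benzylic lactone C–O bond of a 3-arylphthalide to give the 2-benzylbenzoic acid, and aryl benzyl and methyl ethers survive it.

Step 11
Reactants: 15 5-(benzyloxy)-2,4-bis[4-(benzyloxy)benzyl]-3-methoxybenzoic acid
Product: 16 {5-(benzyloxy)-2,4-bis[4-(benzyloxy)benzyl]-3-methoxyphenyl}methanol
Conditions: LiAlH4 (3 equiv), THF, 0→65 °C; then H2O, aq NaOH, H2O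
Reagents that add atoms: none
Why: Hydride reduction of the carboxylic acid to the primary alcohol meets no other reducible group.

Step 12
Reactants: 16 {5-(benzyloxy)-2,4-bis[4-(benzyloxy)benzyl]-3-methoxyphenyl}methanol
Product: 17 5-(benzyloxy)-2,4-bis[4-(benzyloxy)benzyl]-3-methoxybenzaldehyde
Conditions: Dess–Martin periodinane (1.3 equiv), CH2Cl2, 0→25 °C
Reagents that add atoms: none
Why: Dess–Martin oxidation stops cleanly at the aldehyde and does not touch the diarylmethane CH2 groups.

### Ring B acid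

Step 13
Reactants: 18 (3-hydroxyphenyl)acetic acid
Product: 19 benzyl [3-(benzyloxy)phenyl]acetate
Conditions: BnBr (2.3 equiv), K2CO3, DMF, 50 °C
Reagents that add atoms: benzyl bromide, BrCc1ccccc1
Why: Williamson etherification and carboxylate alkylation protect both acidic sites in one operation.

Step 14
Reactants: 19 benzyl [3-(benzyloxy)phenyl]acetate
Product: 20 benzyl [5-(benzyloxy)-2-bromophenyl]acetate
Conditions: NBS (1.02 equiv), MeCN, 0→25 °C, dark
Reagents that add atoms: N-bromosuccinimide, O=C1CCC(=O)N1Br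
Why: Electrophilic aromatic bromination with NBS in acetonitrile is para-selective to the alkoxy donor, which places bromine ortho to the acetate side chain.

Step 15
Reactants: 20 benzyl [5-(benzyloxy)-2-bromophenyl]acetate; 2 [4-(benzyloxy)benzyl]zinc chloride
Product: 21 benzyl {5-(benzyloxy)-2-[4-(benzyloxy)benzyl]phenyl}acetate
Conditions: Pd(OAc)2 (2 mol %), SPhos (4 mol %), THF, 25→50 °C
Reagents that add atoms: none
Why: In this Negishi cross-coupling the mild organozinc neither deprotonates nor attacks the arylacetic ester.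

Step 16
Reactants: 21 benzyl {5-(benzyloxy)-2-[4-(benzyloxy)benzyl]phenyl}acetate
Product: 22 {5-(benzyloxy)-2-[4-(benzyloxy)benzyl]phenyl}acetic acid
Conditions: LiOH (3 equiv), THF/MeOH/H2O, 25 °C; then dilute aq HCl
Reagents that add atoms: lithium hydroxide, [Li+].[OH-]
Why: Saponification of an unhindered ester leaves the aryl benzyl ethers intact.

### Union and endgame

Step 17
Reactants: 22 {5-(benzyloxy)-2-[4-(benzyloxy)benzyl]phenyl}acetic acid; 17 5-(benzyloxy)-2,4-bis[4-(benzyloxy)benzyl]-3-methoxybenzaldehyde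
Product: 24 3-{5-(benzyloxy)-2,4-bis[4-(benzyloxy)benzyl]-3-methoxyphenyl}-2-{5-(benzyloxy)-2-[4-(benzyloxy)benzyl]phenyl}-3-hydroxypropanoic acid (racemic diastereomer mixture), via dilithium enediolate 23 (not isolated)
Conditions: 22 (1.15 equiv), LiN(iPr)2 (2.4 equiv), THF, −78→0 °C; then 17 (1.0 equiv), −78→−20 °C; dilute aq HCl
Reagents that add atoms: none
Why: In this Ivanov-type intermolecular aldol addition the arylacetic acid dianion adds irreversibly at low temperature to a non-enolisable aldehyde and gives the β-hydroxy acid directly, and the two new stereocentres arise as a racemic, mainly anti mixture through a Zimmerman–Traxler chair and are both erased in step 18.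

Step 18
Reactants: 24 3-hydroxy-2,3-diarylpropanoic acid
Product: 26 5-(benzyloxy)-1-(2-{5-(benzyloxy)-2-[4-(benzyloxy)benzyl]phenyl}ethenyl)-2,4-bis[4-(benzyloxy)benzyl]-3-methoxybenzene (E/Z mixture), via oxyphosphonium carboxylate 25 (not isolated)
Conditions: PPh3 (1.5 equiv), DIAD (1.5 equiv), THF, 0→25 °C, then 65 °C, 1 h
Reagents that add atoms: none
Why: In this Mitsunobu-type decarboxylative dehydration, activation of the benzylic hydroxyl triggers a Grob-type fragmentation that expels CO2 and phosphine oxide under neutral conditions, and the alkene geometry does not matter.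

Step 19
Reactants: 26 penta-O-benzyl stilbene
Product: 27 Bleochrin A, 2,4-bis(4-hydroxybenzyl)-5-{2-[5-hydroxy-2-(4-hydroxybenzyl)phenyl]ethyl}-3-methoxyphenol
Conditions: H2 (4 bar), 10% Pd/C, THF/MeOH 1:1, 25 °C
Reagents that add atoms: none
Why: Catalytic hydrogenation saturates the disubstituted alkene and hydrogenolyses all five O-benzyl groups, while the aryl methyl ether and the diarylmethane C–C bonds are inert and no stereocentre remains.

## Compound list
1 | 4-(benzyloxy)benzyl chloride | ClCc1ccc(OCc2ccccc2)cc1 | starting material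
2 | [4-(benzyloxy)benzyl]zinc chloride | Cl[Zn]Cc1ccc(OCc2ccccc2)cc1 | intermediate
3 | 4-bromo-3,5-dihydroxybenzoic acid | OC(=O)c1cc(O)c(Br)c(O)c1 | starting material
4 | methyl 4-bromo-3,5-dihydroxybenzoate | COC(=O)c1cc(O)c(Br)c(O)c1 | intermediate
5 | methyl 3,5-bis(benzyloxy)-4-bromobenzoate | COC(=O)c1cc(OCc2ccccc2)c(Br)c(OCc2ccccc2)c1 | intermediate
6 | methyl 3,5-bis(benzyloxy)-4-[4-(benzyloxy)benzyl]benzoate | COC(=O)c1cc(OCc2ccccc2)c(Cc2ccc(OCc3ccccc3)cc2)c(OCc2ccccc2)c1 | intermediate
7 | aryl iminium chloride (C2–CH=NMe2+ Cl−) | COC(=O)c1cc(OCc2ccccc2)c(Cc2ccc(OCc3ccccc3)cc2)c(OCc2ccccc2)c1C=[N+](C)C.[Cl-] | intermediate (not isolated)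
8 | methyl 3,5-bis(benzyloxy)-4-[4-(benzyloxy)benzyl]-2-formylbenzoate | COC(=O)c1cc(OCc2ccccc2)c(Cc2ccc(OCc3ccccc3)cc2)c(OCc2ccccc2)c1C=O | intermediate
9 | methyl 5-(benzyloxy)-4-[4-(benzyloxy)benzyl]-2-formyl-3-hydroxybenzoate | COC(=O)c1cc(OCc2ccccc2)c(Cc2ccc(OCc3ccccc3)cc2)c(O)c1C=O | intermediate
10 | methyl 5-(benzyloxy)-4-[4-(benzyloxy)benzyl]-2-formyl-3-methoxybenzoate | COC(=O)c1cc(OCc2ccccc2)c(Cc2ccc(OCc3ccccc3)cc2)c(OC)c1C=O | intermediate
11 | 1-(benzyloxy)-4-bromobenzene | Brc1ccc(OCc2ccccc2)cc1 | starting material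
12 | [4-(benzyloxy)phenyl]magnesium bromide | Br[Mg]c1ccc(OCc2ccccc2)cc1 | intermediate
13 | bromomagnesium alkoxide of the diaryl carbinol (racemic) | COC(=O)c1cc(OCc2ccccc2)c(Cc2ccc(OCc3ccccc3)cc2)c(OC)c1C(O[Mg]Br)c1ccc(OCc2ccccc2)cc1 | intermediate (not isolated)
14 | racemic 6-(benzyloxy)-5-[4-(benzyloxy)benzyl]-3-[4-(benzyloxy)phenyl]-4-methoxy-2-benzofuran-1(3H)-one | O=C1OC(c3ccc(OCc4ccccc4)cc3)c2c(OC)c(Cc3ccc(OCc4ccccc4)cc3)c(OCc3ccccc3)cc12 | intermediate
15 | 5-(benzyloxy)-2,4-bis[4-(benzyloxy)benzyl]-3-methoxybenzoic acid | OC(=O)c1cc(OCc2ccccc2)c(Cc2ccc(OCc3ccccc3)cc2)c(OC)c1Cc1ccc(OCc2ccccc2)cc1 | intermediate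
16 | {5-(benzyloxy)-2,4-bis[4-(benzyloxy)benzyl]-3-methoxyphenyl}methanol | OCc1cc(OCc2ccccc2)c(Cc2ccc(OCc3ccccc3)cc2)c(OC)c1Cc1ccc(OCc2ccccc2)cc1 | intermediate
17 | 5-(benzyloxy)-2,4-bis[4-(benzyloxy)benzyl]-3-methoxybenzaldehyde | O=Cc1cc(OCc2ccccc2)c(Cc2ccc(OCc3ccccc3)cc2)c(OC)c1Cc1ccc(OCc2ccccc2)cc1 | intermediate
18 | (3-hydroxyphenyl)acetic acid | OC(=O)Cc1cccc(O)c1 | starting material
19 | benzyl [3-(benzyloxy)phenyl]acetate | O=C(Cc1cccc(OCc2ccccc2)c1)OCc1ccccc1 | intermediate
20 | benzyl [5-(benzyloxy)-2-bromophenyl]acetate | O=C(Cc1cc(OCc2ccccc2)ccc1Br)OCc1ccccc1 | intermediate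
21 | benzyl {5-(benzyloxy)-2-[4-(benzyloxy)benzyl]phenyl}acetate | O=C(Cc1cc(OCc2ccccc2)ccc1Cc1ccc(OCc2ccccc2)cc1)OCc1ccccc1 | intermediate
22 | {5-(benzyloxy)-2-[4-(benzyloxy)benzyl]phenyl}acetic acid | OC(=O)Cc1cc(OCc2ccccc2)ccc1Cc1ccc(OCc2ccccc2)cc1 | intermediate
23 | dilithium enediolate of 22 | [Li]OC(O[Li])=Cc1cc(OCc2ccccc2)ccc1Cc1ccc(OCc2ccccc2)cc1 | intermediate (not isolated)
24 | 3-{5-(benzyloxy)-2,4-bis[4-(benzyloxy)benzyl]-3-methoxyphenyl}-2-{5-(benzyloxy)-2-[4-(benzyloxy)benzyl]phenyl}-3-hydroxypropanoic acid (racemic, diastereomer mixture) | OC(=O)C(c1cc(OCc2ccccc2)ccc1Cc1ccc(OCc2ccccc2)cc1)C(O)c1cc(OCc2ccccc2)c(Cc2ccc(OCc3ccccc3)cc2)c(OC)c1Cc1ccc(OCc2ccccc2)cc1 | intermediate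
25 | oxyphosphonium carboxylate zwitterion of 24 | [O-]C(=O)C(c1cc(OCc2ccccc2)ccc1Cc1ccc(OCc2ccccc2)cc1)C(O[P+](c1ccccc1)(c1ccccc1)c1ccccc1)c1cc(OCc2ccccc2)c(Cc2ccc(OCc3ccccc3)cc2)c(OC)c1Cc1ccc(OCc2ccccc2)cc1 | intermediate (not isolated)
26 | penta-O-benzyl stilbene (E/Z mixture, geometry not specified) | COc1c(Cc2ccc(OCc3ccccc3)cc2)c(OCc2ccccc2)cc(C=Cc2cc(OCc3ccccc3)ccc2Cc2ccc(OCc3ccccc3)cc2)c1Cc1ccc(OCc2ccccc2)cc1 | intermediate
27 | Bleochrin A (achiral) | COc1c(Cc2ccc(O)cc2)c(O)cc(CCc2cc(O)ccc2Cc2ccc(O)cc2)c1Cc1ccc(O)cc1 | target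

## Step count and risk assessment
Total step count: 19, including the two organometallic reagent preparations.
Longest linear sequence: 13 steps from 3 (steps 2–7, 9–12, 17–19).

**Step 5 (Vilsmeier–Haack formylation).**
- Risk: C2 lies between the ester and a benzyloxy group that the C4 arm pushes toward it, and the ester deactivates the ring. Conversion may therefore be poor.
- Fallback: this sets out from 6 and replaces electrophilic formylation by halogenation and metalation. NBS (1.0 equiv, MeCN, 0 °C) gives methyl 3,5-bis(benzyloxy)-4-[4-(benzyloxy)benzyl]-2-bromobenzoate F1.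
- Bromine–magnesium exchange with iPrMgCl·LiCl (THF, −20 °C), helped by the neighbouring ester, gives {2,4-bis(benzyloxy)-3-[4-(benzyloxy)benzyl]-6-(methoxycarbonyl)phenyl}magnesium chloride F2.
- DMF converts this into chloromagnesium (dimethylamino){2,4-bis(benzyloxy)-3-[4-(benzyloxy)benzyl]-6-(methoxycarbonyl)phenyl}methanolate F3. Dilute acid collapses it, and the fallback comes back to the route at 8.

**Step 10 (zinc–alkali opening of the phthalide).**
- Risk: the very lipophilic lactone may react slowly in the heterogeneous aqueous medium.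
- Fallback: this sets out from 14 and switches from electron-transfer to ionic reduction. LiAlH4 (THF, 0 °C) opens the lactone to racemic [4-(benzyloxy)phenyl]{4-(benzyloxy)-3-[4-(benzyloxy)benzyl]-6-(hydroxymethyl)-2-methoxyphenyl}methanol F4.
- Et3SiH/CF3CO2H (CH2Cl2, 0 °C) then removes only the strongly stabilised diaryl carbinol oxygen.
- The neighbouring CH2OH can capture the cation to give racemic 5-(benzyloxy)-6-[4-(benzyloxy)benzyl]-1-[4-(benzyloxy)phenyl]-7-methoxy-1,3-dihydro-2-benzofuran F5. This ether re-ionises under the same acid and is reduced as well.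
- The fallback skips 15 and comes back to the route at 16.

**Step 17 (aldol union).**
- Risk: both partners carry an ortho benzyl arm, so slow addition or retro-aldol on warming could lower the yield.
- Fallback: this sets out from 17 and 22 and replaces the preformed dianion by a thermodynamic Perkin-type condensation. Ac2O and Et3N at 110 °C give (E)-3-{5-(benzyloxy)-2,4-bis[4-(benzyloxy)benzyl]-3-methoxyphenyl}-2-{5-(benzyloxy)-2-[4-(benzyloxy)benzyl]phenyl}prop-2-enoic acid F6.
- F6 is decarboxylated with Cu powder in quinoline at 200 °C. The fallback skips 24 and step 18 and comes back to the route at 26.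

## Further compounds
F1 | step 5 | methyl 3,5-bis(benzyloxy)-4-[4-(benzyloxy)benzyl]-2-bromobenzoate | COC(=O)c1cc(OCc2ccccc2)c(Cc2ccc(OCc3ccccc3)cc2)c(OCc2ccccc2)c1Br
F2 | step 5 | {2,4-bis(benzyloxy)-3-[4-(benzyloxy)benzyl]-6-(methoxycarbonyl)phenyl}magnesium chloride | COC(=O)c1cc(OCc2ccccc2)c(Cc2ccc(OCc3ccccc3)cc2)c(OCc2ccccc2)c1[Mg]Cl
F3 | step 5 | chloromagnesium (dimethylamino){2,4-bis(benzyloxy)-3-[4-(benzyloxy)benzyl]-6-(methoxycarbonyl)phenyl}methanolate | COC(=O)c1cc(OCc2ccccc2)c(Cc2ccc(OCc3ccccc3)cc2)c(OCc2ccccc2)c1C(O[Mg]Cl)N(C)C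
F4 | step 10 | racemic [4-(benzyloxy)phenyl]{4-(benzyloxy)-3-[4-(benzyloxy)benzyl]-6-(hydroxymethyl)-2-methoxyphenyl}methanol | OCc1cc(OCc2ccccc2)c(Cc2ccc(OCc3ccccc3)cc2)c(OC)c1C(O)c1ccc(OCc2ccccc2)cc1
F5 | step 10 | racemic 5-(benzyloxy)-6-[4-(benzyloxy)benzyl]-1-[4-(benzyloxy)phenyl]-7-methoxy-1,3-dihydro-2-benzofuran | COc1c(Cc2ccc(OCc3ccccc3)cc2)c(OCc2ccccc2)cc2COC(c3ccc(OCc4ccccc4)cc3)c12
F6 | step 17 | (E)-3-{5-(benzyloxy)-2,4-bis[4-(benzyloxy)benzyl]-3-methoxyphenyl}-2-{5-(benzyloxy)-2-[4-(benzyloxy)benzyl]phenyl}prop-2-enoic acid | OC(=O)/C(c1cc(OCc2ccccc2)ccc1Cc1ccc(OCc2ccccc2)cc1)=C/c1cc(OCc2ccccc2)c(Cc2ccc(OCc3ccccc3)cc2)c(OC)c1Cc1ccc(OCc2ccccc2)cc1
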